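A small charge of reagent, 0.480 M against 0.80 M of starting material, makes reagent the limiting reagent of this flask if one reagent goes into each product.

common to all: free catalyst 34 mM; added ligand 62 mM

| run | starting material | reagent | remark |
|---|---|---|---|
| violet | 1.1 M | 0.48 M | run made earlier |
| blue | 1.8 M | 0.48 M | run made earlier |
| flask | 0.80 M | 0.480 M |  |

| violet: time / h | violet: product / % | blue: time / h | blue: product / % |
|---|---|---|---|
| 0.667 | 4 | 0.667 | 5 |
| 1.50 | 10 | 1.50 | 10 |
| 3.00 | 17 | 3.00 | 12 |
| 5.00 | 24 | 5.00 | 16 |

(standard deviation of a reading: 2 percentage points)

- apparent order in reagent when 30% of the starting material are converted (percent change of the rate of making product for one percent more reagent charged)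
- apparent order in free catalyst when 30% of the starting material are converted (percent change of the rate of making product for one percent more free catalyst charged)
- factor on the rate of making product when 30% of the starting material are converted if free catalyst is charged twice over

- no earlier run changes the charge of free catalyst; that part of a forecast is a guess
- no earlier run changes the charge of reagent; that part of a forecast is a guess

The reckoning here starts from a balance of reagent at 30% conversion, taking one reagent per starting material converted and reading all of that as product. Call the result the reagent reserve, the reagent still present at that conversion:

reserve = charge − starting material converted = 0.240 M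

The reagent taken by then stays the same when more is charged, so a change in charge is magnified in the reserve:

order in reagent = charge / reserve = 2.00

This assumes a rate first order in reagent, which is a guess. Free catalyst, also a guess at first order, gives order 1 and a factor of 2 on doubling.

The weak link is the balance, which sends each lost reagent into product. The blue run tests it. Its rate falls from 0.120 M h⁻¹ over the first 1.50 h to 0.0360 M h⁻¹ between 3.00 h and 5.00 h. Over the same stretches, the balance lowers blue's mean reagent from 0.390 M to just 0.228 M. Read at first order in reagent, with starting material taken as unchanged, the blue rates imply a further loss of reagent in that run by its late stretch: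

loss = 0.228 M − 0.390 M × 0.0360 M h⁻¹ / 0.120 M h⁻¹ = 0.111 M

With a scatter of 2 percentage points, this is a rough reading. Taken over unchanged to this flask, as an assumption, the loss leaves a reserve of 0.129 M. Suppose the loss scales with the reagent charge and with time, and needs no catalyst, so that doubling free catalyst halves it:

order in reagent = (0.480 M − 0.111 M) / 0.129 M = 2.86

order in free catalyst = 1 + 0.111 M / 0.129 M = 1.86

doubling factor = 2 × (0.240 M − 0.111 M / 2) / 0.129 M = 2.86

The forecast gives 1.8 in reagent, 1.1 in free catalyst and a factor of 2.3, each lower than these figures , and notes that “release of unbound catalyst could give a superlinear gain”.

The flask gives 2.3 in reagent, 3.1 in free catalyst and a factor of 4.66, so the reckoning here runs high on reagent and low on catalyst .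

    starting material + free catalyst → catalyst intermediate A (k = 24.8 M⁻¹ h⁻¹)
    free catalyst + added ligand ⇌ idle complex, settled at all times (K = 3.70 M⁻¹)
    reagent + catalyst intermediate A → catalyst intermediate B (k = 13.4 M⁻¹ h⁻¹)
    2 reagent → homo dimer (k = 0.654 M⁻¹ h⁻¹)
    catalyst intermediate B → free catalyst + product (k = 18.1 h⁻¹)

Against the reserve of 0.240 M, the flask holds 0.0481 M of reagent at 4.00 h, with 31.0% of the starting material gone, and its 0.107 M of homo dimer accounts for 0.214 M of reagent. At that time, the conversion of reagent and catalyst intermediate A into catalyst intermediate B uses reagent faster than the dimerisation does, by a factor of 6.6.

(The numbers in the tables were computed for substances that don't exist; scatter was added.)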